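**Plan**
- Ring D of the target (C1 carboxyl, C2 hydroxyl, C4 methoxy, C6 CH2CH2 bridge) has the oxygen pattern of a 3,5,7-triketo acid whose C2 has condensed with the C7 carbonyl. It is cut across ring D C1–C6 to an open-chain diketo-dioxinone, the dioxinone holding the carboxyl and the C2 oxygen as one acetonide.
- Further cuts: the chain C–C bond next to the distal ketone (keto-dioxinone dianion + N-methoxy-N-methylamide), the ring B–O–ring C diaryl ether (copper-catalysed O-arylation), and the ring A/ring B two-carbon bridge (Horner–Wadsworth–Emmons alkene).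
- Forward: rings A, B and C are bought as benzenoids and joined first (alkene, then ether). The side chain is then extended to the masked tetraketide, and ring D is the only ring built, by base-mediated aldol aromatisation.
- End game: methylation of the single free phenol, hydroxide opening of the acetonide, and one hydrogenation that saturates the A/B alkene and removes the benzyl ether.
- Stereochemistry: the target has no stereocentre. The E-alkene of the A/B bridge is a transient element, carried only so that the last hydrogenation does two jobs.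

Key step: step 7

Remark: ring A = 4-hydroxyphenyl, ring B = the 1,3,5-trisubstituted methoxy ring, ring C = the para-phenylene ring, ring D = the salicylic acid ring. In the step names, Ar = 4-{3-methoxy-5-[(E)-2-(4-benzyloxyphenyl)ethenyl]phenoxy}phenyl (ring C carrying ring B and benzyl-protected ring A).

**Step 1**
Reactants: 1 4-benzyloxybenzyl chloride
Product: 2 diethyl [(4-benzyloxyphenyl)methyl]phosphonate
Conditions: P(OEt)3 (neat, excess), 140 °C, EtCl distilled off
Reagents that add atoms: triethyl phosphite, CCOP(OCC)OCC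
Why: Michaelis–Arbuzov reaction, in which the benzylic chloride alkylates phosphorus and chloride dealkylates the phosphonium ion, a standard route to benzylic phosphonates that leaves the benzyl ether untouched.

**Step 2**
Reactants: 2 diethyl [(4-benzyloxyphenyl)methyl]phosphonate; 3 3-bromo-5-methoxybenzaldehyde
Product: 5 1-bromo-3-methoxy-5-[(E)-2-(4-benzyloxyphenyl)ethenyl]benzene, via potassium phosphonate carbanion 4 (not isolated)
Conditions: KOtBu, THF, 0 °C; then 3, 0 °C to rt
Reagents that add atoms: none
Why: Horner–Wadsworth–Emmons olefination of a non-enolisable aryl aldehyde with a benzylic phosphonate anion, which should give the E-stilbene as one isomer and does not touch the aryl bromide.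

**Step 3**
Reactants: 5 1-bromo-3-methoxy-5-[(E)-2-(4-benzyloxyphenyl)ethenyl]benzene; 6 methyl 3-(4-hydroxyphenyl)propanoate
Product: 7 methyl 3-Ar-propanoate
Conditions: CuI (10 mol %), N,N-dimethylglycine hydrochloride (30 mol %), Cs2CO3, 1,4-dioxane, 90 °C, argon
Reagents that add atoms: none
Why: Ullmann-type diaryl ether synthesis, in which amino-acid-ligated monovalent copper couples an unactivated aryl bromide with a phenoxide at moderate temperature, and anhydrous carbonate in dioxane should spare the methyl ester, the alkene and the benzyl ether.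

**Step 4**
Reactants: 7 methyl 3-Ar-propanoate
Product: 8 N-methoxy-N-methyl-3-Ar-propanamide
Conditions: MeNHOMe·HCl, iPrMgCl, THF, −20 to 0 °C
Reagents that add atoms: N,O-dimethylhydroxylamine hydrochloride, CNOC.Cl
Why: Direct aminolysis of an unhindered methyl ester by the chloromagnesium amide of N,O-dimethylhydroxylamine (Weinreb amide formation), with no other electrophile in the molecule.

**Step 5**
Reactants: 9 2,2,6-trimethyl-4H-1,3-dioxin-4-one
Product: 11 2,2-dimethyl-6-(2-oxopropyl)-4H-1,3-dioxin-4-one, via lithium dienolate 10 (not isolated)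
Conditions: 9 (2 equiv), LiN(SiMe3)2 (2 equiv), THF, −78 °C; then AcCl (1 equiv), −78 °C; aq. NH4Cl
Reagents that add atoms: acetyl chloride, CC(Cl)=O
Why: Vinylogous Claisen-type acylation, in which kinetic deprotonation of the 6-methyl group gives the dienolate that is C-acylated at its exocyclic carbon, with the second equivalent of dienolate taking up the more acidic proton of the product.

**Step 6**
Reactants: 11 2,2-dimethyl-6-(2-oxopropyl)-4H-1,3-dioxin-4-one; 8 N-methoxy-N-methyl-3-Ar-propanamide
Product: 13 2,2-dimethyl-6-(2,4-dioxo-6-Ar-hexyl)-4H-1,3-dioxin-4-one, via dilithium dienolate 12 (not isolated)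
Conditions: 11 (1.5 equiv), LiN(iPr)2 (3.1 equiv), THF, −78 °C; then 8, −78 to −30 °C; 1 M HCl quench; short silica plug
Reagents that add atoms: none
Why: Dianion Claisen condensation in the Weinreb ketone synthesis mode, where the second deprotonation makes the terminal methyl carbon the most reactive site, so it adds regioselectively to the amide, and the chelated tetrahedral adduct holds until the acidic quench and prevents over-addition.

**Step 7**
Reactants: 13 2,2-dimethyl-6-(2,4-dioxo-6-Ar-hexyl)-4H-1,3-dioxin-4-one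
Product: 15 7-hydroxy-2,2-dimethyl-5-(2-Ar-ethyl)-4H-1,3-benzodioxin-4-one, via cyclic aldol adduct 14 (not isolated)
Conditions: Et3N, CH2Cl2, 4 Å MS, rt
Reagents that add atoms: none
Why: Triethylamine enolises the diketone and, through the CH2 next to the dioxinone, the vinylogous ester, so dioxinone C5 becomes the carbon end of an extended dienolate and adds to the distal ketone, forming the ring D C1–C6 bond (adduct 14); loss of water and enolisation of the remaining ketone then aromatise the new carbocycle. The closest known reaction type is the base-mediated biomimetic aldol aromatisation of diketo-dioxinones to resorcylate acetonides, the laboratory counterpart of the fold used by stilbenecarboxylate-forming polyketide synthases. Ring D closes in a 6-(enolexo)-exo-trig aldol mode, which Baldwin's rules for enolates favour. No stereocentre is set, because both sp3 centres of 14 are erased on dehydration and tautomerisation. The step needs carbon–carbon aldol closure to beat O-cyclisation to a 4-pyranone and Claisen-type attack on the ester carbonyl; the dioxinone carbonyl is a poorly electrophilic, acetal-locked vinylogous carbonate that cannot open to a ketene at room temperature, and a mild amine base without acid favours the carbon nucleophile. Because the acetonide keeps the carboxyl and the ortho oxygen masked, the only free hydroxyl in 15 is the one at C7 (ring D C4), which must become the methyl ether.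

**Step 8**
Reactants: 15 7-hydroxy-2,2-dimethyl-5-(2-Ar-ethyl)-4H-1,3-benzodioxin-4-one
Product: 16 7-methoxy-2,2-dimethyl-5-(2-Ar-ethyl)-4H-1,3-benzodioxin-4-one
Conditions: MeI, K2CO3, acetone, 40 °C
Reagents that add atoms: iodomethane, CI
Why: Williamson ether synthesis on the only acidic hydroxyl of the molecule, so no regiochemical choice arises and the ester stays locked in the acetonide.

**Step 9**
Reactants: 16 7-methoxy-2,2-dimethyl-5-(2-Ar-ethyl)-4H-1,3-benzodioxin-4-one
Product: 17 2-hydroxy-4-methoxy-6-(2-Ar-ethyl)benzoic acid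
Conditions: aq. KOH (48%), DMSO, 80 °C; then 1 M HCl, 0 °C
Reagents that add atoms: potassium hydroxide, [K+].[OH-]; water, O
Why: Saponification of the aryl ester of the benzodioxinone, in which hydroxide adds to the lactone carbonyl and the expelled hemiketal collapses to acetone and the phenoxide; forcing conditions are needed for the 2,6-disubstituted benzoate, and cold acidification should avoid decarboxylation.

**Step 10**
Reactants: 17 2-hydroxy-4-methoxy-6-(2-Ar-ethyl)benzoic acid
Product: 18 2-hydroxy-6-[2-(4-{3-[2-(4-hydroxyphenyl)ethyl]-5-methoxyphenoxy}phenyl)ethyl]-4-methoxybenzoic acid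
Conditions: H2 (1 atm), 10% Pd/C, EtOAc/MeOH, rt
Reagents that add atoms: none
Why: Heterogeneous catalytic hydrogenation, which should saturate the stilbene alkene and hydrogenolyse the O-benzyl ether in one operation while aryl methyl ethers, the diaryl ether and the salicylic acid are inert.

**Compound list**
1 | 4-benzyloxybenzyl chloride [1-(benzyloxy)-4-(chloromethyl)benzene] | ClCc1ccc(OCc2ccccc2)cc1 | starting material
2 | diethyl [(4-benzyloxyphenyl)methyl]phosphonate | CCOP(=O)(OCC)Cc1ccc(OCc2ccccc2)cc1 | intermediate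
3 | 3-bromo-5-methoxybenzaldehyde | COc1cc(Br)cc(C=O)c1 | starting material
4 | potassium salt of the benzylic carbanion of 2 (formed in the flask, not isolated) | [K+].CCOP(=O)(OCC)[CH-]c1ccc(OCc2ccccc2)cc1 | intermediate
5 | 1-bromo-3-methoxy-5-[(E)-2-(4-benzyloxyphenyl)ethenyl]benzene | COc1cc(Br)cc(/C=C/c2ccc(OCc3ccccc3)cc2)c1 | intermediate
6 | methyl 3-(4-hydroxyphenyl)propanoate | COC(=O)CCc1ccc(O)cc1 | starting material
7 | methyl 3-[4-(3-{(E)-2-[4-(benzyloxy)phenyl]ethenyl}-5-methoxyphenoxy)phenyl]propanoate | COC(=O)CCc1ccc(Oc2cc(OC)cc(/C=C/c3ccc(OCc4ccccc4)cc3)c2)cc1 | intermediate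
8 | N-methoxy-N-methyl-3-[4-(3-{(E)-2-[4-(benzyloxy)phenyl]ethenyl}-5-methoxyphenoxy)phenyl]propanamide | CON(C)C(=O)CCc1ccc(Oc2cc(OC)cc(/C=C/c3ccc(OCc4ccccc4)cc3)c2)cc1 | intermediate
9 | 2,2,6-trimethyl-4H-1,3-dioxin-4-one | CC1=CC(=O)OC(C)(C)O1 | starting material
10 | lithium 2,2-dimethyl-6-methylidene-1,3-dioxin-4-olate, the dienolate of 9 (formed in the flask, not isolated) | [Li+].C=C1C=C([O-])OC(C)(C)O1 | intermediate
11 | 2,2-dimethyl-6-(2-oxopropyl)-4H-1,3-dioxin-4-one | CC(=O)CC1=CC(=O)OC(C)(C)O1 | intermediate
12 | dilithium dienolate (dianion) of 11 (formed in the flask, not isolated) | [Li+].[Li+].C=C([O-])C=C1C=C([O-])OC(C)(C)O1 | intermediate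
13 | 6-{6-[4-(3-{(E)-2-[4-(benzyloxy)phenyl]ethenyl}-5-methoxyphenoxy)phenyl]-2,4-dioxohexyl}-2,2-dimethyl-4H-1,3-dioxin-4-one | CC1(C)OC(CC(=O)CC(=O)CCc2ccc(Oc3cc(OC)cc(/C=C/c4ccc(OCc5ccccc5)cc4)c3)cc2)=CC(=O)O1 | intermediate
14 | cyclic aldol adduct: 5-hydroxy-2,2-dimethyl-5-(2-Ar-ethyl)-4a,5,6,7-tetrahydro-1,3-benzodioxine-4,7-dione with the C8=C8a double bond (mixture of diastereomers, formed in the flask, not isolated) | CC1(C)OC2=CC(=O)CC(O)(CCc3ccc(Oc4cc(OC)cc(/C=C/c5ccc(OCc6ccccc6)cc5)c4)cc3)C2C(=O)O1 | intermediate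
15 | 5-{2-[4-(3-{(E)-2-[4-(benzyloxy)phenyl]ethenyl}-5-methoxyphenoxy)phenyl]ethyl}-7-hydroxy-2,2-dimethyl-4H-1,3-benzodioxin-4-one | CC1(C)Oc2cc(O)cc(CCc3ccc(Oc4cc(OC)cc(/C=C/c5ccc(OCc6ccccc6)cc5)c4)cc3)c2C(=O)O1 | intermediate
16 | 5-{2-[4-(3-{(E)-2-[4-(benzyloxy)phenyl]ethenyl}-5-methoxyphenoxy)phenyl]ethyl}-7-methoxy-2,2-dimethyl-4H-1,3-benzodioxin-4-one | CC1(C)Oc2cc(OC)cc(CCc3ccc(Oc4cc(OC)cc(/C=C/c5ccc(OCc6ccccc6)cc5)c4)cc3)c2C(=O)O1 | intermediate
17 | 2-{2-[4-(3-{(E)-2-[4-(benzyloxy)phenyl]ethenyl}-5-methoxyphenoxy)phenyl]ethyl}-6-hydroxy-4-methoxybenzoic acid | COc1cc(O)c(C(=O)O)c(CCc2ccc(Oc3cc(OC)cc(/C=C/c4ccc(OCc5ccccc5)cc4)c3)cc2)c1 | intermediate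
18 | 2-hydroxy-6-[2-(4-{3-[2-(4-hydroxyphenyl)ethyl]-5-methoxyphenoxy}phenyl)ethyl]-4-methoxybenzoic acid (CNP0188714.0) | COc1cc(CCc2ccc(O)cc2)cc(Oc2ccc(CCc3cc(OC)cc(O)c3C(=O)O)cc2)c1 | target

**Step count**
Total steps: 10. Longest linear sequence: 9 steps (1 → 2 → 5 → 7 → 8 → 13 → 15 → 16 → 17 → 18, that is steps 1–4 and 6–10); step 5 is a one-step side branch that supplies 11.

**Steps most likely to fail**

1. Step 6. The dianion may act as a base toward the α-CH2 of the amide instead of adding, leaving the coupling incomplete, and the sensitive product may partly cyclise or decompose during quench and chromatography. Fallback (aldol then oxidation instead of acylation), setting out from 8 and returning at 13: reduction of 8 with iBu2AlH in THF at −78 °C should give the aldehyde 3-Ar-propanal F1. Addition of the dianion 12 (from 11 and LiN(iPr)2) to this far more electrophilic partner at −78 °C should give the racemic β-hydroxy ketone 6-(4-hydroxy-2-oxo-6-Ar-hexyl)-2,2-dimethyl-4H-1,3-dioxin-4-one F2. Oxidation with Dess–Martin periodinane in CH2Cl2 should then deliver diketo-dioxinone 13.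

2. Step 7. Oxygen cyclisation to a 4-pyranone may compete with the carbon aldol closure, or dehydration of the aldol adduct may stall so that aromatisation is incomplete. Fallback (open the dioxinone before folding), setting out from 13 and returning at 18: heating 13 in toluene at 110 °C with benzyl alcohol should expel acetone and trap the acylketene as the open-chain ester benzyl 3,5,7-trioxo-9-Ar-nonanoate F3. Its β-keto ester carbon is a stronger aldol donor, so Cs2CO3 in iPrOH/CH2Cl2 followed by dilute HCl should effect the same C2-to-C7 aldol aromatisation to benzyl 2,4-dihydroxy-6-(2-Ar-ethyl)benzoate F4. MeI and K2CO3 in acetone should methylate only the 4-hydroxyl, the 2-hydroxyl being hydrogen-bonded to the ester, to give benzyl 2-hydroxy-4-methoxy-6-(2-Ar-ethyl)benzoate F5. Hydrogenation over Pd/C should then cleave the benzyl ester and the benzyl ether and saturate the alkene, giving 18 directly.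

3. Step 3. Oxidative addition to the electron-rich aryl bromide may be slow, so that long heating brings hydrodebromination or loss of the methyl ester. Fallback (oxidative copper coupling of a boronic acid at room temperature), setting out from 5 and returning at 7: bromine–lithium exchange on 5 with nBuLi in THF at −78 °C, quench with B(OiPr)3 and aqueous acid should give {3-methoxy-5-[(E)-2-(4-benzyloxyphenyl)ethenyl]phenyl}boronic acid F6. Chan–Lam coupling of F6 with phenol 6 (Cu(OAc)2, pyridine, 4 Å MS, CH2Cl2, air, rt) should then give diaryl ether 7.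

**Further compounds**
F1 | step 6 | 3-[4-(3-{(E)-2-[4-(benzyloxy)phenyl]ethenyl}-5-methoxyphenoxy)phenyl]propanal | O=CCCc1ccc(Oc2cc(OC)cc(/C=C/c3ccc(OCc4ccccc4)cc3)c2)cc1
F2 | step 6 | 6-{6-[4-(3-{(E)-2-[4-(benzyloxy)phenyl]ethenyl}-5-methoxyphenoxy)phenyl]-4-hydroxy-2-oxohexyl}-2,2-dimethyl-4H-1,3-dioxin-4-one (racemic) | CC1(C)OC(CC(=O)CC(O)CCc2ccc(Oc3cc(OC)cc(/C=C/c4ccc(OCc5ccccc5)cc4)c3)cc2)=CC(=O)O1
F3 | step 7 | benzyl 9-[4-(3-{(E)-2-[4-(benzyloxy)phenyl]ethenyl}-5-methoxyphenoxy)phenyl]-3,5,7-trioxononanoate | O=C(CC(=O)CC(=O)CC(=O)CCc1ccc(Oc2cc(OC)cc(/C=C/c3ccc(OCc4ccccc4)cc3)c2)cc1)OCc1ccccc1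
F4 | step 7 | benzyl 2-{2-[4-(3-{(E)-2-[4-(benzyloxy)phenyl]ethenyl}-5-methoxyphenoxy)phenyl]ethyl}-4,6-dihydroxybenzoate | O=C(OCc1ccccc1)c1c(O)cc(O)cc1CCc1ccc(Oc2cc(OC)cc(/C=C/c3ccc(OCc4ccccc4)cc3)c2)cc1
F5 | step 7 | benzyl 2-{2-[4-(3-{(E)-2-[4-(benzyloxy)phenyl]ethenyl}-5-methoxyphenoxy)phenyl]ethyl}-6-hydroxy-4-methoxybenzoate | COc1cc(O)c(C(=O)OCc2ccccc2)c(CCc2ccc(Oc3cc(OC)cc(/C=C/c4ccc(OCc5ccccc5)cc4)c3)cc2)c1
F6 | step 3 | {3-methoxy-5-[(E)-2-(4-benzyloxyphenyl)ethenyl]phenyl}boronic acid | COc1cc(B(O)O)cc(/C=C/c2ccc(OCc3ccccc3)cc2)c1
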